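**Retrosynthetic overview**
1. Target ⇒ cut the depside ester bond C(acyl)–O(aryl): olivetolic acid (4-OH as nucleophile) + 2,4-dimethoxy-6-propylbenzoyl chloride. The CO2H and 2-OH of olivetolic acid are masked in the flask as a phenylboronate chelate (the new step).
2. Acid chloride ⇒ 2,4-dimethoxy-6-propylbenzoic acid ⇒ lateral ethylation (CH3 → CH2CH2CH3) of 2,4-dimethoxy-6-methylbenzoic acid.
3. Rings: both benzene rings are bought intact (ring A = resorcylic acid ring, ring B = dimethoxybenzoyl ring). No permanent ring is formed; only a transient six-membered boron chelate on ring A is closed and reopened in the last step.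

Assumption: the target has no stereocentre and is achiral, so there is no enantiomer to set; 2,4-dimethoxy-6-methylbenzoic acid and olivetolic acid are taken as catalogue chemicals.

**Step 1**
Reactants: 1 2,4-dimethoxy-6-methylbenzoic acid
Product: 4 2,4-dimethoxy-6-propylbenzoic acid, via lateral dilithio dianion 2 (not isolated), via lithium 2,4-dimethoxy-6-propylbenzoate 3 (not isolated)
Conditions: LiN(iPr)2 (LDA, commercial solution, 2.2 equiv), THF, −78 to 0 °C; EtI (1.2 equiv), −78 °C to rt; 1 M HCl
Reagents that add atoms: iodoethane, CCI
Why: Two equivalents of LDA give the carboxylate and then the conjugated benzylic carbanion of the o-toluate, which is ethylated by SN2 attack on iodoethane (lateral lithiation–alkylation of an o-toluic acid dianion); the lithium carboxylate is a poor nucleophile in THF and stays unalkylated, and no stereocentre is formed.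

**Step 2**
Reactants: 4 2,4-dimethoxy-6-propylbenzoic acid
Product: 5 2,4-dimethoxy-6-propylbenzoyl chloride
Conditions: (COCl)2 (1.5 equiv), N,N-dimethylformamide (2 mol%), CH2Cl2, 0 °C to rt; evaporate, strip with toluene, use crude
Reagents that add atoms: oxalyl chloride, O=C(Cl)C(=O)Cl
Why: Acid chloride formation through the Vilsmeier-type chloroiminium species works on hindered benzoic acids at room temperature, leaves the aryl methyl ethers untouched and gives only volatile by-products.

**Step 3**
Reactants: 5 2,4-dimethoxy-6-propylbenzoyl chloride; 6 olivetolic acid (2,4-dihydroxy-6-pentylbenzoic acid)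
Product: 9 4-[(2,4-dimethoxy-6-propylbenzoyl)oxy]-2-hydroxy-6-pentylbenzoic acid, via benzodioxaborinone 7 (not isolated), via boron-masked depside 8 (not isolated)
Conditions: 6, PhB(OH)2 (1.05 equiv), 4 Å MS, CH2Cl2/THF, rt; then 5 (1.1 equiv), iPr2NEt (2.5 equiv), 4-(dimethylamino)pyridine (DMAP, 10 mol%), 0 °C to rt; then THF/H2O, rt
Reagents that add atoms: none
Why: Proposed new method: phenylboronic acid condenses with the CO2H/2-OH pair of 6 to the six-membered benzodioxaborinone 7 (the known binding mode of salicylic acids to arylboronic acids), which takes the carboxyl group and the chelated phenol out of play so that the 4-OH is the only nucleophile left; its phenoxide (iPr2NEt, whose binding makes boron four-coordinate and damps the acyloxyboron carbonyl) attacks the DMAP-activated hindered aroyl chloride 5 by addition–elimination to give 8, and water then cleaves both B–O bonds and returns PhB(OH)2; the closest known reaction type is the one-pot phenylboronate masking of cis-diols for site-selective acylation of sugars, not yet shown for a hydroxy-salicylic acid or for depside formation; no stereocentre is formed.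

**Compound list**
1 | 2,4-dimethoxy-6-methylbenzoic acid | Cc1cc(OC)cc(OC)c1C(=O)O | starting material
2 | lateral dilithio dianion of 1 (lithium carboxylate, lithiated at the ring CH3) | [Li+].[Li+].[CH2-]c1cc(OC)cc(OC)c1C(=O)[O-] | intermediate
3 | lithium 2,4-dimethoxy-6-propylbenzoate | [Li+].CCCc1cc(OC)cc(OC)c1C(=O)[O-] | intermediate
4 | 2,4-dimethoxy-6-propylbenzoic acid | CCCc1cc(OC)cc(OC)c1C(=O)O | intermediate
5 | 2,4-dimethoxy-6-propylbenzoyl chloride | CCCc1cc(OC)cc(OC)c1C(=O)Cl | intermediate
6 | olivetolic acid (2,4-dihydroxy-6-pentylbenzoic acid) | CCCCCc1cc(O)cc(O)c1C(=O)O | starting material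
7 | 7-hydroxy-5-pentyl-2-phenyl-4H-1,3,2-benzodioxaborin-4-one | CCCCCc1cc(O)cc2OB(c3ccccc3)OC(=O)c12 | intermediate
8 | 4-oxo-5-pentyl-2-phenyl-4H-1,3,2-benzodioxaborin-7-yl 2,4-dimethoxy-6-propylbenzoate | CCCCCc1cc(OC(=O)c3c(CCC)cc(OC)cc3OC)cc2OB(c4ccccc4)OC(=O)c12 | intermediate
9 | 4-[(2,4-dimethoxy-6-propylbenzoyl)oxy]-2-hydroxy-6-pentylbenzoic acid (achiral) | CCCCCc1cc(OC(=O)c2c(CCC)cc(OC)cc2OC)cc(O)c1C(=O)O | target

**Step count and risks**
Total step count: 3. Longest linear sequence: 3 steps (1 → 4 → 5 → 9); olivetolic acid 6 enters in the last step.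

Most likely to fail, in this order:

Step 3 (the proposed new step). The boronate mask may not hold under the acylation, or the acyloxyboron carbonyl of 7 may itself be attacked and give oligomers. The fallback uses known chemistry with a benzyl ester as protecting group; it sets out from 6 (with acid 4 as partner) and comes back at 9. Olivetolic acid 6 is alkylated at the carboxylate only (BnBr, KHCO3, DMF, rt) to benzyl 2,4-dihydroxy-6-pentylbenzoate F1. Acid 4 is stirred with trifluoroacetic anhydride in toluene to give 2,4-dimethoxy-6-propylbenzoic trifluoroacetic anhydride F2. F2 acylates the free 4-OH of F1 (the 2-OH is held in a hydrogen bond to the ester carbonyl) to benzyl 4-[(2,4-dimethoxy-6-propylbenzoyl)oxy]-2-hydroxy-6-pentylbenzoate F3. Hydrogenolysis (H2, Pd/C, EtOAc, rt) removes the benzyl group and gives 9.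

Step 1. The dianion may form incompletely or aggregate, ring lithiation may compete, or a second ethylation may occur. The fallback changes from the unprotected dianion to an ester monoanion; it sets out from 1 and comes back at 3 (and from there at 4). Acid 1 is O-methylated (MeI, K2CO3, DMF, rt) to methyl 2,4-dimethoxy-6-methylbenzoate F4. LDA (1.1 equiv, THF, −78 °C) gives the lateral benzylic lithio anion of the ester F5, which is ethylated with iodoethane to methyl 2,4-dimethoxy-6-propylbenzoate F6. The hindered ester is cleaved with LiOH in DMSO/H2O at 100 °C to the lithium salt 3, which is acidified to 4 as in step 1.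

Step 2. The electron-rich acid chloride may be partly hydrolysed on handling, or the ring may be attacked by the chloroiminium species. The fallback changes the class of acyl donor; it sets out from 4 and comes back at 8. Acid 4 with cyanuric fluoride and pyridine in CH2Cl2 (0 °C to rt) gives 2,4-dimethoxy-6-propylbenzoyl fluoride F7, which survives aqueous work-up and silica. F7 is used in place of 5 under the conditions of step 3 (iPr2NEt, DMAP) to acylate the boronate 7 and gives 8, which is hydrolysed to 9 as before.

**Further compounds**
F1 | step 3 | benzyl 2,4-dihydroxy-6-pentylbenzoate | CCCCCc1cc(O)cc(O)c1C(=O)OCc1ccccc1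
F2 | step 3 | 2,4-dimethoxy-6-propylbenzoic trifluoroacetic anhydride | CCCc1cc(OC)cc(OC)c1C(=O)OC(=O)C(F)(F)F
F3 | step 3 | benzyl 4-[(2,4-dimethoxy-6-propylbenzoyl)oxy]-2-hydroxy-6-pentylbenzoate | CCCCCc1cc(OC(=O)c2c(CCC)cc(OC)cc2OC)cc(O)c1C(=O)OCc1ccccc1
F4 | step 1 | methyl 2,4-dimethoxy-6-methylbenzoate | Cc1cc(OC)cc(OC)c1C(=O)OC
F5 | step 1 | lateral benzylic lithio anion of methyl 2,4-dimethoxy-6-methylbenzoate | [Li+].[CH2-]c1cc(OC)cc(OC)c1C(=O)OC
F6 | step 1 | methyl 2,4-dimethoxy-6-propylbenzoate | CCCc1cc(OC)cc(OC)c1C(=O)OC
F7 | step 2 | 2,4-dimethoxy-6-propylbenzoyl fluoride | CCCc1cc(OC)cc(OC)c1C(=O)F
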